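**Retrosynthetic overview**
1. Target 23 ⇐ bis-silyl ketone 22 ⇐ alcohol 21; C9′ is a sacrificial carbinol that is oxidised last.
2. C5′–C6′ bond: copper acetylide of alkyne 18 + allylic bromide 8, then saturation of the alkyne.
3. 18 ⇐ aldehyde 14 (C10′ bought in the L-serine-derived glycerate 9) + allenylzinc from (R)-but-3-yn-2-ol 15 (C8′ by centre → axis → centre transfer).
4. 8 ⇐ chroman 7 ⇐ seco diol 6 by photochemical aryl C–H/O–H closure of the O1–C8a bond (key step; C2 is the untouched linalool carbinol carbon); 6 ⇐ (R)-linalool 3 + aryl bromide 2.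
5. Rings: the benzene ring is bought; the dihydropyran ring is the only ring formed (step 4).

Assumption: 1, 3, 9 and 15 are bought (3, 9, 15 as single enantiomers); primed numbers count the side chain from chroman C2 (C8′ methyl-bearing CH, C9′ ketone, C10′ carbinol).

Step 1
Reactants: 1 3-bromo-5-methylphenol
Product: 2 (3-bromo-5-methylphenoxy)triisopropylsilane
Conditions: i-Pr3SiCl, imidazole, DMF, rt
Reagents that add atoms: chlorotriisopropylsilane, CC(C)[Si](Cl)(C(C)C)C(C)C
Why: Standard phenol silylation; the bulky silyl ether survives the later base, SeO2, copper and oxidation steps and shields the ring position ortho to oxygen.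

Step 2
Reactants: 3 (R)-linalool; 2 (3-bromo-5-methylphenoxy)triisopropylsilane
Product: 5 (3R)-3,7-dimethyl-1-[3-methyl-5-(triisopropylsilyloxy)phenyl]oct-6-en-3-ol, via alkylborane 4 (not isolated)
Conditions: 9-BBN (2.2 equiv), THF, 0 °C → rt; then 2, Pd(dppf)Cl2 (3 mol %), K3PO4 (3 M aq), THF/DMF, 55 °C
Reagents that add atoms: none
Why: 9-BBN hydroborates only the monosubstituted alkene (anti-Markovnikov) and the B-alkyl Suzuki–Miyaura coupling forms C4–C4a; the future C2 stereocentre is the bought linalool carbinol carbon and is not touched.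

Step 3
Reactants: 5 (3R)-3,7-dimethyl-1-[3-methyl-5-(triisopropylsilyloxy)phenyl]oct-6-en-3-ol
Product: 6 (2E,6R)-2,6-dimethyl-8-[3-methyl-5-(triisopropylsilyloxy)phenyl]oct-2-ene-1,6-diol
Conditions: SeO2 (0.3 equiv), t-BuOOH (3 equiv), salicylic acid (10 mol %), CH2Cl2, 0 °C → rt
Reagents that add atoms: tert-butyl hydroperoxide, CC(C)(C)OO; selenium dioxide (oxygen carrier), O=[Se]=O
Why: SeO2-catalysed allylic oxidation (ene reaction then [2,3]-shift) hydroxylates selectively the (E)-methyl of the trisubstituted alkene, giving the C5′ handle with E geometry.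

Step 4
Reactants: 6 (2E,6R)-2,6-dimethyl-8-[3-methyl-5-(triisopropylsilyloxy)phenyl]oct-2-ene-1,6-diol
Product: 7 (2E)-5-[(2R)-2,8-dimethyl-6-(triisopropylsilyloxy)chroman-2-yl]-2-methylpent-2-en-1-ol
Conditions: 3,6-di-tert-butyl-9-mesityl-10-phenylacridinium tetrafluoroborate (5 mol %), Co(dmgH)2(py)Cl (5 mol %), MeCN, 450 nm LEDs, N2, rt
Reagents that add atoms: none
Why: Proposed new method: intramolecular dehydrogenative aryl C–H/O–H coupling of a tertiary alcohol, in which the excited acridinium oxidises the silyloxyarene (easier to oxidise than the hydroxyl-deactivated alkene) to its radical cation, the tethered tertiary hydroxyl attacks the ring carbon para to the silyloxy group (six-membered ring; the other ortho site is blocked by the silyl group) and the cobaloxime removes H• and H+ as H2 to re-aromatise, so O1–C8a forms while the linalool C–O bond and its (R) centre are never broken; the closest known reaction types are acridinium-photoredox site-selective arene C–H amination and photoredox/cobaloxime dehydrogenative lactonisation of 2-arylbenzoic acids, neither shown for a tertiary alcohol closing a chroman.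

Step 5
Reactants: 7 (2E)-5-[(2R)-2,8-dimethyl-6-(triisopropylsilyloxy)chroman-2-yl]-2-methylpent-2-en-1-ol
Product: 8 (2R)-2-[(3E)-5-bromo-4-methylpent-3-en-1-yl]-2,8-dimethyl-6-(triisopropylsilyloxy)chroman
Conditions: CBr4, PPh3, CH2Cl2, 0 °C
Reagents that add atoms: tetrabromomethane, BrC(Br)(Br)Br
Why: Appel bromination substitutes the primary allylic alcohol by SN2 without allylic shift, keeping the E alkene.

Step 6
Reactants: 9 methyl (4S)-2,2-dimethyl-1,3-dioxolane-4-carboxylate
Product: 11 (4R)-2,2-dimethyl-4-(2-methylprop-1-en-1-yl)-1,3-dioxolane, via aldehyde 10 (not isolated)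
Conditions: i-Bu2AlH (1.05 equiv), CH2Cl2, −78 °C; then Ph3P=CMe2 (from i-PrPPh3I, n-BuLi, THF), −78 °C → rt
Reagents that add atoms: isopropyltriphenylphosphonium iodide, CC(C)[P+](c1ccccc1)(c1ccccc1)c1ccccc1.[I-]
Why: Partial ester reduction then Wittig olefination with a non-stabilised symmetrical ylide (no E/Z issue); the stereocentre (future C10′) is the bought glycerate carbon and is carried through unchanged.

Step 7
Reactants: 11 (4R)-2,2-dimethyl-4-(2-methylprop-1-en-1-yl)-1,3-dioxolane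
Product: 12 (2R)-4-methylpent-3-ene-1,2-diol
Conditions: PPTS (10 mol %), MeOH, rt
Reagents that add atoms: none
Why: Mild acid-catalysed transketalisation removes the acetonide without ionising the allylic C–O bond.

Step 8
Reactants: 12 (2R)-4-methylpent-3-ene-1,2-diol
Product: 13 (2R)-4-methyl-1,2-bis(triethylsilyloxy)pent-3-ene
Conditions: Et3SiCl (2.4 equiv), imidazole, CH2Cl2, 0 °C → rt
Reagents that add atoms: chlorotriethylsilane, CC[Si](Cl)(CC)CC
Why: Routine double silylation; the two ethers are told apart in the next step.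

Step 9
Reactants: 13 (2R)-4-methyl-1,2-bis(triethylsilyloxy)pent-3-ene
Product: 14 (2R)-4-methyl-2-(triethylsilyloxy)pent-3-enal
Conditions: (COCl)2, DMSO, CH2Cl2, −78 → −30 °C; then Et3N, −78 °C; used crude
Reagents that add atoms: none
Why: Under Swern conditions a primary triethylsilyl ether is cleaved and oxidised in one pot much faster than a secondary one (oxidative desilylation); low temperature avoids epimerisation and conjugation of the α-silyloxy β,γ-unsaturated aldehyde.

Step 10
Reactants: 15 (2R)-but-3-yn-2-ol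
Product: 16 (2R)-but-3-yn-2-yl methanesulfonate
Conditions: MsCl, Et3N, CH2Cl2, −78 → 0 °C
Reagents that add atoms: methanesulfonyl chloride, CS(Cl)(=O)=O
Why: Sulfonylation of the bought carbinol gives the leaving group for stereospecific allenylmetal formation.

Step 11
Reactants: 14 (2R)-4-methyl-2-(triethylsilyloxy)pent-3-enal; 16 (2R)-but-3-yn-2-yl methanesulfonate
Product: 18 (3S,4S,5R)-3,7-dimethyl-5-(triethylsilyloxy)oct-6-en-1-yn-4-ol, via allenylzinc 17 (not isolated)
Conditions: Pd(OAc)2 (5 mol %), PPh3 (5 mol %), Et2Zn (3 equiv), THF, −78 → −20 °C; aq NH4Cl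
Reagents that add atoms: none
Why: Marshall propargylation, in which anti SN2′ attack of zerovalent palladium and Pd-to-Zn exchange turn the bought carbinol centre into an allenylzinc axis that adds through a cyclic SE2′ transition state, setting C8′ (S) anti to the new C9′ carbinol, matched with Felkin–Anh attack on the α-silyloxy aldehyde; the butynol carbons stay in the product and C9′ is later oxidised.

Step 12
Reactants: 18 (3S,4S,5R)-3,7-dimethyl-5-(triethylsilyloxy)oct-6-en-1-yn-4-ol; 8 (2R)-2-[(3E)-5-bromo-4-methylpent-3-en-1-yl]-2,8-dimethyl-6-(triisopropylsilyloxy)chroman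
Product: 20 (2R)-2-[(3E,8S,9S,10R)-9-hydroxy-4,8,12-trimethyl-10-(triethylsilyloxy)trideca-3,11-dien-6-yn-1-yl]-2,8-dimethyl-6-(triisopropylsilyloxy)chroman, via copper acetylide 19 (not isolated)
Conditions: CuI (1.0 equiv), K2CO3 (1.5 equiv), DMF, rt
Reagents that add atoms: none
Why: Copper-mediated alkynyl–allyl coupling (SN2 at the unhindered primary allylic carbon) forms C5′–C6′ with the E alkene kept; the weak carbonate base avoids silyl migration between O9′ and O10′.

Step 13
Reactants: 20 (2R)-2-[(3E,8S,9S,10R)-9-hydroxy-4,8,12-trimethyl-10-(triethylsilyloxy)trideca-3,11-dien-6-yn-1-yl]-2,8-dimethyl-6-(triisopropylsilyloxy)chroman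
Product: 21 (2R)-2-[(3E,8S,9S,10R)-9-hydroxy-4,8,12-trimethyl-10-(triethylsilyloxy)trideca-3,11-dien-1-yl]-2,8-dimethyl-6-(triisopropylsilyloxy)chroman
Conditions: H2 (1 atm), RhCl(PPh3)3 (10 mol %), benzene/EtOH, rt
Reagents that add atoms: none
Why: Chemoselective homogeneous hydrogenation saturates the alkyne (through the cis-alkene) while the two trisubstituted alkenes are inert to this catalyst.

Step 14
Reactants: 21 (2R)-2-[(3E,8S,9S,10R)-9-hydroxy-4,8,12-trimethyl-10-(triethylsilyloxy)trideca-3,11-dien-1-yl]-2,8-dimethyl-6-(triisopropylsilyloxy)chroman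
Product: 22 (3E,8S,10R)-1-[(2R)-2,8-dimethyl-6-(triisopropylsilyloxy)chroman-2-yl]-4,8,12-trimethyl-10-(triethylsilyloxy)trideca-3,11-dien-9-one
Conditions: Dess–Martin periodinane, pyridine, CH2Cl2, 0 °C → rt
Reagents that add atoms: none
Why: Buffered Dess–Martin oxidation of the only free alcohol gives the ketone without enolisation, so C8′ and C10′ keep their configuration.

Step 15
Reactants: 22 (3E,8S,10R)-1-[(2R)-2,8-dimethyl-6-(triisopropylsilyloxy)chroman-2-yl]-4,8,12-trimethyl-10-(triethylsilyloxy)trideca-3,11-dien-9-one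
Product: 23 (3E,8S,10R)-10-hydroxy-1-[(2R)-6-hydroxy-2,8-dimethylchroman-2-yl]-4,8,12-trimethyltrideca-3,11-dien-9-one
Conditions: Bu4NF/AcOH (1:1), THF, 0 °C → rt
Reagents that add atoms: none
Why: Acetic-acid-buffered fluoride desilylation removes both silyl ethers under near-neutral conditions, avoiding base-induced isomerisation of the α-hydroxy β,γ-unsaturated ketone.

**Compound list**
1 | 3-bromo-5-methylphenol | Cc1cc(O)cc(Br)c1 | starting material
2 | (3-bromo-5-methylphenoxy)triisopropylsilane | Cc1cc(O[Si](C(C)C)(C(C)C)C(C)C)cc(Br)c1 | intermediate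
3 | (R)-linalool, (3R)-3,7-dimethylocta-1,6-dien-3-ol | CC(C)=CCC[C@@](C)(O)C=C | starting material
4 | 9-[(3S)-3-hydroxy-3,7-dimethyloct-6-en-1-yl]-9-borabicyclo[3.3.1]nonane | CC(C)=CCC[C@@](C)(O)CCB1C2CCCC1CCC2 | intermediate (not isolated)
5 | (3R)-3,7-dimethyl-1-[3-methyl-5-(triisopropylsilyloxy)phenyl]oct-6-en-3-ol | CC(C)=CCC[C@@](C)(O)CCc1cc(C)cc(O[Si](C(C)C)(C(C)C)C(C)C)c1 | intermediate
6 | (2E,6R)-2,6-dimethyl-8-[3-methyl-5-(triisopropylsilyloxy)phenyl]oct-2-ene-1,6-diol | OC/C(C)=C/CC[C@@](C)(O)CCc1cc(C)cc(O[Si](C(C)C)(C(C)C)C(C)C)c1 | intermediate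
7 | (2E)-5-[(2R)-2,8-dimethyl-6-(triisopropylsilyloxy)chroman-2-yl]-2-methylpent-2-en-1-ol | OC/C(C)=C/CC[C@]1(C)CCc2cc(O[Si](C(C)C)(C(C)C)C(C)C)cc(C)c2O1 | intermediate
8 | (2R)-2-[(3E)-5-bromo-4-methylpent-3-en-1-yl]-2,8-dimethyl-6-(triisopropylsilyloxy)chroman | BrC/C(C)=C/CC[C@]1(C)CCc2cc(O[Si](C(C)C)(C(C)C)C(C)C)cc(C)c2O1 | intermediate
9 | methyl (4S)-2,2-dimethyl-1,3-dioxolane-4-carboxylate | COC(=O)[C@@H]1COC(C)(C)O1 | starting material
10 | (4S)-2,2-dimethyl-1,3-dioxolane-4-carbaldehyde | O=C[C@@H]1COC(C)(C)O1 | intermediate (not isolated)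
11 | (4R)-2,2-dimethyl-4-(2-methylprop-1-en-1-yl)-1,3-dioxolane | CC(C)=C[C@@H]1COC(C)(C)O1 | intermediate
12 | (2R)-4-methylpent-3-ene-1,2-diol | CC(C)=C[C@@H](O)CO | intermediate
13 | (2R)-4-methyl-1,2-bis(triethylsilyloxy)pent-3-ene | CC(C)=C[C@@H](O[Si](CC)(CC)CC)CO[Si](CC)(CC)CC | intermediate
14 | (2R)-4-methyl-2-(triethylsilyloxy)pent-3-enal | CC(C)=C[C@@H](O[Si](CC)(CC)CC)C=O | intermediate
15 | (2R)-but-3-yn-2-ol | C#C[C@@H](C)O | starting material
16 | (2R)-but-3-yn-2-yl methanesulfonate | C#C[C@@H](C)OS(C)(=O)=O | intermediate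
17 | ethyl[(aS)-buta-1,2-dien-1-yl]zinc | CC([H])=[C@@]=C([H])[Zn]CC | intermediate (not isolated)
18 | (3S,4S,5R)-3,7-dimethyl-5-(triethylsilyloxy)oct-6-en-1-yn-4-ol | CC(C)=C[C@@H](O[Si](CC)(CC)CC)[C@@H](O)[C@@H](C)C#C | intermediate
19 | copper acetylide of 18 | CC(C)=C[C@@H](O[Si](CC)(CC)CC)[C@@H](O)[C@@H](C)C#C[Cu] | intermediate (not isolated)
20 | (2R)-2-[(3E,8S,9S,10R)-9-hydroxy-4,8,12-trimethyl-10-(triethylsilyloxy)trideca-3,11-dien-6-yn-1-yl]-2,8-dimethyl-6-(triisopropylsilyloxy)chroman | CC(C)=C[C@@H](O[Si](CC)(CC)CC)[C@@H](O)[C@@H](C)C#CC/C(C)=C/CC[C@]1(C)CCc2cc(O[Si](C(C)C)(C(C)C)C(C)C)cc(C)c2O1 | intermediate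
21 | (2R)-2-[(3E,8S,9S,10R)-9-hydroxy-4,8,12-trimethyl-10-(triethylsilyloxy)trideca-3,11-dien-1-yl]-2,8-dimethyl-6-(triisopropylsilyloxy)chroman | CC(C)=C[C@@H](O[Si](CC)(CC)CC)[C@@H](O)[C@@H](C)CCC/C(C)=C/CC[C@]1(C)CCc2cc(O[Si](C(C)C)(C(C)C)C(C)C)cc(C)c2O1 | intermediate
22 | (3E,8S,10R)-1-[(2R)-2,8-dimethyl-6-(triisopropylsilyloxy)chroman-2-yl]-4,8,12-trimethyl-10-(triethylsilyloxy)trideca-3,11-dien-9-one | CC(C)=C[C@@H](O[Si](CC)(CC)CC)C(=O)[C@@H](C)CCC/C(C)=C/CC[C@]1(C)CCc2cc(O[Si](C(C)C)(C(C)C)C(C)C)cc(C)c2O1 | intermediate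
23 | (3E,8S,10R)-10-hydroxy-1-[(2R)-6-hydroxy-2,8-dimethylchroman-2-yl]-4,8,12-trimethyltrideca-3,11-dien-9-one (CNP0273237.1) | CC(C)=C[C@@H](O)C(=O)[C@@H](C)CCC/C(C)=C/CC[C@]1(C)CCc2cc(O)cc(C)c2O1 | target

**Totals.** 15 steps in all. Longest linear sequence: 9 steps (1–5, then 12–15; the branch 6–9, 11, 12–15 is equally long).

**Origin of the stereocentres.** C2 is bought in (R)-linalool; C10′ is bought in the glycerate 9; C8′ is controlled by the bought centre of (R)-but-3-yn-2-ol through the allenylzinc; C9′ is temporary.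

**Three steps most likely to fail**

Step 4, the new photochemical ring closure: the electron-rich chroman product may be over-oxidised, or attack may occur ortho to oxygen. The fallback uses known chemistry and sets out from 2. NBS in MeCN brominates para to the silyloxy group to give (3,4-dibromo-5-methylphenoxy)triisopropylsilane F1. B-alkyl Suzuki–Miyaura coupling of borane 4 at the less hindered bromide (Pd(dppf)Cl2, K3PO4) gives (3R)-1-[2-bromo-3-methyl-5-(triisopropylsilyloxy)phenyl]-3,7-dimethyloct-6-en-3-ol F2. Intramolecular palladium-catalysed aryl ether formation from the tertiary alcohol (Pd(OAc)2, 2-(di-tert-butylphosphino)-1,1′-binaphthyl, Cs2CO3, toluene, 80 °C) gives (2R)-2,8-dimethyl-2-(4-methylpent-3-en-1-yl)-6-(triisopropylsilyloxy)chroman F3 with the tertiary C–O bond intact. SeO2/t-BuOOH allylic oxidation of F3 then comes back to the route at 7.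

Step 9, the one-pot oxidative desilylation: selectivity between the two silyl ethers may be incomplete and the aldehyde is labile. The fallback sets out from 13: selective methanolysis of the primary silyl ether (PPTS, MeOH/CH2Cl2, −20 °C) gives (2R)-4-methyl-2-(triethylsilyloxy)pent-3-en-1-ol F4, and Dess–Martin oxidation at 0 °C comes back at 14.

Step 13, saturation of the alkyne beside two trisubstituted alkenes: the rhodium catalyst may stall at the alkene or be slow on the internal alkyne. The fallback sets out from 20: semi-hydrogenation over Pd/CaCO3 poisoned with Pb(OAc)2 (quinoline, H2) gives (2R)-2-[(3E,6Z,8S,9S,10R)-9-hydroxy-4,8,12-trimethyl-10-(triethylsilyloxy)trideca-3,6,11-trien-1-yl]-2,8-dimethyl-6-(triisopropylsilyloxy)chroman F5. Diimide (2-nitrobenzenesulfonylhydrazide, Et3N, CH2Cl2) then reduces only the cis-disubstituted alkene and comes back at 21.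

**Further compounds**
F1 | step 4 | (3,4-dibromo-5-methylphenoxy)triisopropylsilane | Cc1cc(O[Si](C(C)C)(C(C)C)C(C)C)cc(Br)c1Br
F2 | step 4 | (3R)-1-[2-bromo-3-methyl-5-(triisopropylsilyloxy)phenyl]-3,7-dimethyloct-6-en-3-ol | CC(C)=CCC[C@@](C)(O)CCc1cc(O[Si](C(C)C)(C(C)C)C(C)C)cc(C)c1Br
F3 | step 4 | (2R)-2,8-dimethyl-2-(4-methylpent-3-en-1-yl)-6-(triisopropylsilyloxy)chroman | CC(C)=CCC[C@]1(C)CCc2cc(O[Si](C(C)C)(C(C)C)C(C)C)cc(C)c2O1
F4 | step 9 | (2R)-4-methyl-2-(triethylsilyloxy)pent-3-en-1-ol | CC(C)=C[C@@H](O[Si](CC)(CC)CC)CO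
F5 | step 13 | (2R)-2-[(3E,6Z,8S,9S,10R)-9-hydroxy-4,8,12-trimethyl-10-(triethylsilyloxy)trideca-3,6,11-trien-1-yl]-2,8-dimethyl-6-(triisopropylsilyloxy)chroman | CC(C)=C[C@@H](O[Si](CC)(CC)CC)[C@@H](O)[C@@H](C)/C=C\C/C(C)=C/CC[C@]1(C)CCc2cc(O[Si](C(C)C)(C(C)C)C(C)C)cc(C)c2O1
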